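**Assumption:** the target SMILES has no stereocentre and no stereogenic double bond, so cathafuran C is a single achiral compound and no enantiocontrol is needed. The only stereocentre on the route (the carbinol carbon in 13–16) is formed racemic and is destroyed in step 6.

**Retrosynthetic overview**
1. Furan ring last: desilylative Sonogashira coupling and 5-endo-dig closure of chromene alkyne 17 with 4-iodoresorcinol 18. The hindered aryl–C2 bond is already present as the aryl–alkyne bond.
2. Pyran ring before that: acid-triggered MOM loss and cyclodehydration of an aryl prenyl carbinol. The carbinol and the C-prenyl group both come from dibromide 9 by two Br/Li exchanges (prenal, then prenyl bromide).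
3. Dibromide 9 comes from regioselective bromination of aryl alkyne 8. The aryl–alkyne bond is made by the key step, an iodine-triggered 1,2-aryl shift from boron to carbon in an alkynyl boronate.
4. Boronate 3 comes from Ir-catalysed meta C–H borylation of bis-MOM resorcinol; the central benzene ring is resorcinol itself.
5. Ring order: benzene rings preformed (two resorcinols), then the pyran ring, then the furan ring.

**Step 1**
Reactants: 1 resorcinol
Product: 2 1,3-bis(methoxymethoxy)benzene
Conditions: NaH (2.4 equiv), MOMCl (2.4 equiv), DMF, 0 °C → rt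
Reagents that add atoms: chloromethyl methyl ether (MOMCl), COCCl
Why: Williamson-type O-alkylation of the bis-phenoxide gives the bis-MOM acetal, which tolerates the borylation and organolithium steps and directs the later bromination.

**Step 2**
Reactants: 2 1,3-bis(methoxymethoxy)benzene
Product: 3 2-[3,5-bis(methoxymethoxy)phenyl]-4,4,5,5-tetramethyl-1,3,2-dioxaborolane
Conditions: [Ir(OMe)(cod)]2 (1 mol%), dtbpy (2 mol%), B2pin2 (0.55 equiv), THF, 80 °C
Reagents that add atoms: bis(pinacolato)diboron, CC1(C)OB(OC1(C)C)B1OC(C)(C)C(C)(C)O1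
Why: Ir-catalysed C–H borylation is sterically controlled, so a 1,3-disubstituted arene is borylated only at the mutually meta C5 position, which electrophilic chemistry cannot reach.

**Step 3**
Reactants: 3 2-[3,5-bis(methoxymethoxy)phenyl]-4,4,5,5-tetramethyl-1,3,2-dioxaborolane; 4 ethynyltrimethylsilane
Product: 8 {[3,5-bis(methoxymethoxy)phenyl]ethynyl}trimethylsilane, via lithium (trimethylsilyl)acetylide 5 (not isolated), via lithium [3,5-bis(methoxymethoxy)phenyl](pinacolato)[(trimethylsilyl)ethynyl]borate 6 (not isolated), via 2-[(E)-1-[3,5-bis(methoxymethoxy)phenyl]-2-iodo-2-(trimethylsilyl)ethenyl]-4,4,5,5-tetramethyl-1,3,2-dioxaborolane 7 (not isolated)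
Conditions: 4, n-BuLi (1.15 equiv), THF, −78 °C; then 3, −78 °C, 1 h; I2 (1.1 equiv), THF, −78 °C; NaOMe (1.2 equiv)/MeOH, −78 → −20 °C; pH 7 buffer, aq. Na2S2O3
Reagents that add atoms: none
Why: Proposed new method: iodine-triggered 1,2-metallate rearrangement of a lithium aryl(alkynyl)pinacolboronate, in which I+ attacks the silyl-bearing alkyne carbon of 6 (the developing charge at the boron-bearing carbon is stabilised by the C–B and the β C–Si bonds), the aryl group shifts from boron to carbon anti to iodine to give 7, and methoxide then expels the boryl and iodide groups (β-deiodoboration) to release the alkyne; the unhindered aryl boronate should bind the acetylide tightly enough at −78 °C to avoid the dissociation that defeats this sequence with secondary alkyl pinacol boronates; the closest known reactions are the iodine-induced alkyne synthesis from lithium alkynyl(trialkyl)borates and the Zweifel olefination of aryl pinacol boronates.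

**Step 4**
Reactants: 8 {[3,5-bis(methoxymethoxy)phenyl]ethynyl}trimethylsilane
Product: 9 {[2,6-dibromo-3,5-bis(methoxymethoxy)phenyl]ethynyl}trimethylsilane
Conditions: NBS (2.1 equiv), MeCN, 0 °C → rt, dark
Reagents that add atoms: N-bromosuccinimide, O=C1CCC(=O)N1Br
Why: Electrophilic aromatic bromination of 1-substituted 3,5-dialkoxybenzenes goes to the two positions ortho to the C1 substituent (each ortho to one OMOM and para to the other) and not to the shielded position between the two OMOM groups; the silylalkyne is inert to NBS without silver or fluoride.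

**Step 5**
Reactants: 9 {[2,6-dibromo-3,5-bis(methoxymethoxy)phenyl]ethynyl}trimethylsilane; 10 3-methylbut-2-enal; 11 1-bromo-3-methylbut-2-ene
Product: 15 1-{4,6-bis(methoxymethoxy)-3-(3-methylbut-2-en-1-yl)-2-[(trimethylsilyl)ethynyl]phenyl}-3-methylbut-2-en-1-ol (racemic), via {[2-bromo-6-lithio-3,5-bis(methoxymethoxy)phenyl]ethynyl}trimethylsilane 12 (not isolated), via lithium 1-{3-bromo-4,6-bis(methoxymethoxy)-2-[(trimethylsilyl)ethynyl]phenyl}-3-methylbut-2-en-1-olate 13 (not isolated), via lithium 1-{3-lithio-4,6-bis(methoxymethoxy)-2-[(trimethylsilyl)ethynyl]phenyl}-3-methylbut-2-en-1-olate 14 (not isolated)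
Conditions: t-BuLi (2.0 equiv), THF, −78 °C, 10 min; 10 (1.05 equiv), −78 °C; t-BuLi (2.1 equiv), −78 °C, 10 min; CuBr·SMe2 (10 mol%), 11 (1.2 equiv), −78 → −20 °C; H2O
Reagents that add atoms: none
Why: Two consecutive bromine–lithium exchanges on the symmetrical dibromide give first a 1,2-addition to the enal and then a Cu-catalysed SN2 allylation with prenyl bromide, each exchange being much faster at −78 °C than deprotonation between the OMOM groups; the carbinol stereocentre is formed racemic and is erased in step 6.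

**Step 6**
Reactants: 15 1-{4,6-bis(methoxymethoxy)-3-(3-methylbut-2-en-1-yl)-2-[(trimethylsilyl)ethynyl]phenyl}-3-methylbut-2-en-1-ol (crude)
Product: 17 2,2-dimethyl-6-(3-methylbut-2-en-1-yl)-5-[(trimethylsilyl)ethynyl]-2H-chromen-7-ol, via 4-(1-hydroxy-3-methylbut-2-en-1-yl)-6-(3-methylbut-2-en-1-yl)-5-[(trimethylsilyl)ethynyl]benzene-1,3-diol 16 (not isolated)
Conditions: HCl (1 M in MeOH), 0 → 40 °C
Reagents that add atoms: none
Why: Acidic methanolysis removes both MOM acetals while the benzylic, allylic alcohol ionises to an o-quinone-methide-type allyl cation that the freed ortho phenol captures at the tertiary terminus (cyclodehydration, the usual fate of 1-(2-hydroxyaryl)-3-methylbut-2-en-1-ols, giving the 2,2-dimethyl-2H-chromene); the alkynylsilane is acid-stable.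

**Step 7**
Reactants: 1 resorcinol
Product: 18 4-iodobenzene-1,3-diol
Conditions: ICl (1.0 equiv), Et2O, 0 °C → rt
Reagents that add atoms: iodine monochloride, ClI
Why: Electrophilic aromatic iodination with ICl in ether goes to C4 of resorcinol (ortho to one OH, para to the other), giving the o-iodophenol needed for benzofuran annulation.

**Step 8**
Reactants: 17 2,2-dimethyl-6-(3-methylbut-2-en-1-yl)-5-[(trimethylsilyl)ethynyl]-2H-chromen-7-ol; 18 4-iodobenzene-1,3-diol
Product: 21 cathafuran C, 5-(6-hydroxy-1-benzofuran-2-yl)-2,2-dimethyl-6-(3-methylbut-2-en-1-yl)-2H-chromen-7-ol, via 5-ethynyl-2,2-dimethyl-6-(3-methylbut-2-en-1-yl)-2H-chromen-7-ol 19 (not isolated), via 5-[(2,4-dihydroxyphenyl)ethynyl]-2,2-dimethyl-6-(3-methylbut-2-en-1-yl)-2H-chromen-7-ol 20 (not isolated)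
Conditions: Pd(PPh3)2Cl2 (5 mol%), CuI (10 mol%), CsF (3 equiv), Et3N/DMF (1:3), degassed, 70 °C
Reagents that add atoms: none
Why: Fluoride-promoted in situ desilylation feeds a Sonogashira coupling with the o-iodophenol, and the resulting o-alkynylphenol closes by Cu/Pd-assisted 5-endo-dig hydroalkoxylation (domino Sonogashira/heteroannulation to a 2-arylbenzofuran); the hydroxyl para to iodine becomes the 6-OH, and the East phenol is meta to the alkyne and cannot compete.

**Compound list**
1 | resorcinol (benzene-1,3-diol) | Oc1cccc(O)c1 | starting material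
2 | 1,3-bis(methoxymethoxy)benzene | COCOc1cccc(OCOC)c1 | intermediate
3 | 2-[3,5-bis(methoxymethoxy)phenyl]-4,4,5,5-tetramethyl-1,3,2-dioxaborolane | COCOc1cc(OCOC)cc(c1)B1OC(C)(C)C(C)(C)O1 | intermediate
4 | ethynyltrimethylsilane | C#C[Si](C)(C)C | starting material
5 | lithium (trimethylsilyl)acetylide | [Li]C#C[Si](C)(C)C | intermediate
6 | lithium [3,5-bis(methoxymethoxy)phenyl](pinacolato)[(trimethylsilyl)ethynyl]borate | [Li+].COCOc1cc(OCOC)cc(c1)[B-]1(OC(C)(C)C(C)(C)O1)C#C[Si](C)(C)C | intermediate
7 | 2-[(E)-1-[3,5-bis(methoxymethoxy)phenyl]-2-iodo-2-(trimethylsilyl)ethenyl]-4,4,5,5-tetramethyl-1,3,2-dioxaborolane (aryl and iodine trans) | COCOc1cc(OCOC)cc(c1)/C(B1OC(C)(C)C(C)(C)O1)=C(/I)[Si](C)(C)C | intermediate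
8 | {[3,5-bis(methoxymethoxy)phenyl]ethynyl}trimethylsilane | COCOc1cc(OCOC)cc(c1)C#C[Si](C)(C)C | intermediate
9 | {[2,6-dibromo-3,5-bis(methoxymethoxy)phenyl]ethynyl}trimethylsilane | COCOc1cc(OCOC)c(Br)c(C#C[Si](C)(C)C)c1Br | intermediate
10 | 3-methylbut-2-enal (prenal) | CC(C)=CC=O | starting material
11 | 1-bromo-3-methylbut-2-ene (prenyl bromide) | CC(C)=CCBr | starting material
12 | {[2-bromo-6-lithio-3,5-bis(methoxymethoxy)phenyl]ethynyl}trimethylsilane | COCOc1cc(OCOC)c(Br)c(C#C[Si](C)(C)C)c1[Li] | intermediate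
13 | lithium 1-{3-bromo-4,6-bis(methoxymethoxy)-2-[(trimethylsilyl)ethynyl]phenyl}-3-methylbut-2-en-1-olate (racemic) | [Li]OC(C=C(C)C)c1c(OCOC)cc(OCOC)c(Br)c1C#C[Si](C)(C)C | intermediate
14 | lithium 1-{3-lithio-4,6-bis(methoxymethoxy)-2-[(trimethylsilyl)ethynyl]phenyl}-3-methylbut-2-en-1-olate (racemic) | [Li]OC(C=C(C)C)c1c(OCOC)cc(OCOC)c([Li])c1C#C[Si](C)(C)C | intermediate
15 | 1-{4,6-bis(methoxymethoxy)-3-(3-methylbut-2-en-1-yl)-2-[(trimethylsilyl)ethynyl]phenyl}-3-methylbut-2-en-1-ol (racemic) | OC(C=C(C)C)c1c(OCOC)cc(OCOC)c(CC=C(C)C)c1C#C[Si](C)(C)C | intermediate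
16 | 4-(1-hydroxy-3-methylbut-2-en-1-yl)-6-(3-methylbut-2-en-1-yl)-5-[(trimethylsilyl)ethynyl]benzene-1,3-diol (racemic) | OC(C=C(C)C)c1c(O)cc(O)c(CC=C(C)C)c1C#C[Si](C)(C)C | intermediate
17 | 2,2-dimethyl-6-(3-methylbut-2-en-1-yl)-5-[(trimethylsilyl)ethynyl]-2H-chromen-7-ol | CC(C)=CCc1c(O)cc2OC(C)(C)C=Cc2c1C#C[Si](C)(C)C | intermediate
18 | 4-iodobenzene-1,3-diol (4-iodoresorcinol) | Oc1ccc(I)c(O)c1 | intermediate
19 | 5-ethynyl-2,2-dimethyl-6-(3-methylbut-2-en-1-yl)-2H-chromen-7-ol | CC(C)=CCc1c(O)cc2OC(C)(C)C=Cc2c1C#C | intermediate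
20 | 5-[(2,4-dihydroxyphenyl)ethynyl]-2,2-dimethyl-6-(3-methylbut-2-en-1-yl)-2H-chromen-7-ol | CC(C)=CCc1c(O)cc2OC(C)(C)C=Cc2c1C#Cc1ccc(O)cc1O | intermediate
21 | cathafuran C, 5-(6-hydroxy-1-benzofuran-2-yl)-2,2-dimethyl-6-(3-methylbut-2-en-1-yl)-2H-chromen-7-ol (achiral) | CC(C)=CCc1c(O)cc2c(c1-c1cc3ccc(O)cc3o1)C=CC(C)(C)O2 | target

**Step count**
Total: 8 steps. Longest linear sequence: 7 steps (steps 1–6, then 8); step 7 is a one-step side branch.

**Three steps most likely to fail**

Step 3 (the proposed new step). The ate complex 6 may dissociate so that iodine traps the free acetylide, or the methoxide may partly desilylate the product. The fallback uses known chemistry, sets out from 3 and comes back at 8. Compound 3 is combined with vinyl bromide and LDA (THF, −78 °C; the α-lithiated vinyl bromide is trapped in situ as the boronate) and then treated with I2 and NaOMe/MeOH. This established Zweifel-type sequence gives 1-(1-bromoethenyl)-3,5-bis(methoxymethoxy)benzene F1. LDA (2.2 equiv, THF, −78 → 0 °C) then eliminates HBr to give lithium [3,5-bis(methoxymethoxy)phenyl]acetylide F2, which is silylated in the same flask with TMSCl to give 8.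

Step 5 (one-pot double functionalisation). The alkoxide 13 may be O-prenylated, may attack the neighbouring alkyne, or the stoichiometry of the second exchange may drift. The fallback sets out from 9 and comes back at 15. It separates the two C–C bond formations and reverses their order, so that no alkoxide is present when prenyl bromide is added. Compound 9 is treated with t-BuLi (2.0 equiv, −78 °C), CuBr·SMe2 (cat.) and 11 to give {[2-bromo-3,5-bis(methoxymethoxy)-6-(3-methylbut-2-en-1-yl)phenyl]ethynyl}trimethylsilane F3, a stable bromide that is purified. A second exchange (t-BuLi, 2.0 equiv, −78 °C) followed by 10 then gives 15.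

Step 6 (acid cascade). The allyl cation may be trapped by methanol, the prenyl phenol may close to a chroman, or the new chromene may add methanol. The fallback sets out from 15 and comes back at 17, building the pyran ring through a chromanone. MnO2 (CH2Cl2, rt) oxidises 15 to 1-{4,6-bis(methoxymethoxy)-3-(3-methylbut-2-en-1-yl)-2-[(trimethylsilyl)ethynyl]phenyl}-3-methylbut-2-en-1-one F4. HCl/MeOH (50 °C) removes the MOM groups and the ortho phenol closes by oxa-Michael addition to give 7-hydroxy-2,2-dimethyl-6-(3-methylbut-2-en-1-yl)-5-[(trimethylsilyl)ethynyl]-2,3-dihydro-4H-chromen-4-one F5. NaBH4 (MeOH, 0 °C) gives 2,2-dimethyl-6-(3-methylbut-2-en-1-yl)-5-[(trimethylsilyl)ethynyl]-3,4-dihydro-2H-chromene-4,7-diol F6 (racemic). PPTS (cat., toluene, 60 °C) dehydrates it to 17.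

**Further compounds**
F1 | step 3 | 1-(1-bromoethenyl)-3,5-bis(methoxymethoxy)benzene | C=C(Br)c1cc(OCOC)cc(OCOC)c1
F2 | step 3 | lithium [3,5-bis(methoxymethoxy)phenyl]acetylide | [Li]C#Cc1cc(OCOC)cc(OCOC)c1
F3 | step 5 | {[2-bromo-3,5-bis(methoxymethoxy)-6-(3-methylbut-2-en-1-yl)phenyl]ethynyl}trimethylsilane | COCOc1cc(OCOC)c(CC=C(C)C)c(C#C[Si](C)(C)C)c1Br
F4 | step 6 | 1-{4,6-bis(methoxymethoxy)-3-(3-methylbut-2-en-1-yl)-2-[(trimethylsilyl)ethynyl]phenyl}-3-methylbut-2-en-1-one | O=C(C=C(C)C)c1c(OCOC)cc(OCOC)c(CC=C(C)C)c1C#C[Si](C)(C)C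
F5 | step 6 | 7-hydroxy-2,2-dimethyl-6-(3-methylbut-2-en-1-yl)-5-[(trimethylsilyl)ethynyl]-2,3-dihydro-4H-chromen-4-one | CC(C)=CCc1c(O)cc2OC(C)(C)CC(=O)c2c1C#C[Si](C)(C)C
F6 | step 6 | 2,2-dimethyl-6-(3-methylbut-2-en-1-yl)-5-[(trimethylsilyl)ethynyl]-3,4-dihydro-2H-chromene-4,7-diol (racemic) | CC(C)=CCc1c(O)cc2OC(C)(C)CC(O)c2c1C#C[Si](C)(C)C
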